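## Numbering and assumptions

Ring atoms: C1 (quaternary), C2=C3, C4 (ester carbinol), C5 (tertiary carbinol), C6=C7, C8 (ketone), C9 (bearing CH2OH)=C10, C11. Side chain on C1: C1′–C2′–C3′(OH)–isopropenyl. In this numbering the target is (1S,4R,5R,3′R), and each of the three ring double bonds holds its two ring carbons cis.

Assumption: the hand of the chiral catalysts in steps 2 and 15 is written as the usual facial models suggest; if these substrates show the opposite sense, the mirror-image catalyst is used and nothing else changes.

## Analysis of the target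

The target is a single eleven-membered carbocycle (C1–C11). C1 carries a methyl group and a 3-hydroxy-4-methylpent-4-enyl chain, C4 a 3-methylbut-2-enoate (senecioate), C5 a methyl group and a free hydroxyl, and C9 a hydroxymethyl group. The ring holds three cis double bonds; C6=C7 and C9=C10 flank the C8 ketone as a cross-conjugated dienone, and C2=C3 sits between the quaternary C1 and the C4 carbinol. There are four stereocentres: C1 (S, all-carbon quaternary), C4 (R) and C5 (R), which are vicinal and syn (threo) along C3–C4–C5–C6, and C3′ (R), insulated from the ring by two methylenes. C1, the C4/C5 pair and C3′ cannot relay stereochemistry to one another, so each must be set in the absolute sense. Sensitive groups are the ester next to a free tertiary alcohol (acyl shift under base), the cis γ-hydroxy enone (hemiketal formation, cis-to-trans isomerisation), the α-hydroxymethyl enone (a Michael acceptor) and the allylic alcohols (acid). The main difficulties are closing a strained medium ring with three cis alkenes and building a quaternary centre whose three carbon arms are chemically alike. The strategy rests on those arms: they end at C2, C10 and C3′, and a C10=C3′ double bond with oxygen on C3′ turns C1, C11, C10, C3′, C2′ and C1′ into a six-membered ring. That ring is the silyl enol ether of a 4-formyl-4-methylcyclohexanone, a Diels–Alder adduct of methacrolein with a 2-silyloxybutadiene.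

## Retrosynthetic reasoning

**Target 36 back to macrocyclic alcohol 34.** The last operations are only adjustments: removal of three silyl ethers from 35 and oxidation of the C8 carbinol of 34. The ring is closed at the alcohol level because a carbinol at C8 can come from a carbonyl addition, and the new C8 stereocentre is erased by the oxidation, so the ring closure has no stereochemical task.

**34 to open-chain iodo-enal 32 (C8–C9).** The ring is cut between the ketone carbon and the trisubstituted alkene. This places an unhindered aldehyde on one side and an alkenyl iodide on the other. The C9=C10 geometry is fixed in the open chain and is retained by an alkenylchromium addition (Nozaki–Hiyama–Kishi reaction), which tolerates the ester and silyl ethers. C2–C3 or C3–C4 would put the reacting centres next to the quaternary C1 or C5; C4–C5 would force two stereocentres to be made during ring closure.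

**32 to butenolide 25.** The cis γ-oxygenated enal C5–C6=C7–C8 is a ring-opened butenolide. Reducing lactone 25 to triol 27 keeps the cis geometry and turns the ring oxygen into the C5 hydroxyl. The senecioate (from acid chloride 29) can only be attached after this hydride step, which fixes the order: silylate the primary alcohol (28), acylate C4 (30), silylate C5 (31), oxidise C8 (32).

**25 to alkyne 24 (C2=C3).** The cis alkene is taken back to an alkyne. The alkyne survives the earlier ozonolysis, sets the geometry by syn addition of hydrogen, and gives a linear, unhindered ynal for the preceding bond formation.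

**24 to ynal 20 and silyloxyfuran 22 (C4–C5).** Cutting between the two carbinol carbons gives an aldehyde and a γ-nucleophilic furan, made in one step from lactone 21. One vinylogous Mukaiyama aldol then delivers both stereocentres, the C5 methyl, the cis C6=C7 alkene and C8 at the acid oxidation level. The forward step must select one face of each partner (like topicity) under catalyst control, because C1 is too far away to help.

**20 to bis-silyl ether 18 (C3–C4).** The formyl carbon C4 is added to the terminal alkyne by formylation of acetylide 19. It is placed late so that no aldehyde has to be carried through the arm chemistry.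

**18 to keto aldehyde 12 and ylide 14 (C9=C10).** The iodoalkene with its allylic oxygen is taken back to (Z)-α-iodo enoate 15. The C9=C10 bond is cut by a Wittig disconnection to the C10 aldehyde of 12 and stabilised ylide 14, made from 13; a stabilised ylide puts iodine cis to C11. The C3′ carbinol of 16 comes from enantioselective reduction of the isopropenyl ketone; the ester reduction (17) and double silylation (18) follow.

**12 to hydroxy acid 8 and Grignard reagent 10 (C3′–C4′ bond).** The isopropenyl ketone is disconnected at the carbonyl to the N-methoxy-N-methylamide 9 of acid 8. The C10 terminus is kept as an alcohol during the Grignard addition (11) and oxidised afterwards.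

**8 to cyclohexene 6 (C10=C3′).** The C10 alcohol and the C3′ acid are the two ends of a cleaved silyl enol ether. Ozonolysis of 6 with hydride work-up gives both, already different in oxidation level and in length (two and three carbons from C1). The enol ether is the only element that tells the two arms apart, so it is cleaved directly and never hydrolysed to the symmetrical ketone.

**6 to aldehyde 4 (C2–C3).** The ethynyl group comes from the formyl group by one-carbon homologation under aprotic basic conditions, which the enol ether tolerates.

**4 to diene 2 and methacrolein 3 (C1–C11 and C1′–C2′).** The cyclohexene is a [4+2] adduct. The forward reaction must give the 1,4-regioisomer and one enantiomer at C1. Diene 2 comes in one step from methyl vinyl ketone 1, so the risk of the route sits in this cycloaddition.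

## Alternatives that were turned down

Alternative 1: Disconnection at C9–C10 with later movement of oxygen. In the forward step Ni(cod)2 (zerovalent nickel), a bulky N-heterocyclic carbene and Et3SiH would couple a terminal alkyne at its internal carbon with a C10 aldehyde in an open chain. This would give the eleven-membered ring A1 with an exocyclic methylene on C9 and a silyl ether on C10. In its favour: the macrocyclisation is catalytic, needs no alkenyl iodide and no stoichiometric chromium, and the ring-forming partners are simple to prepare; on these points it is stronger than the chosen route. Against it: A1 has the oxygen on the wrong carbon. A 1,3-allylic transposition must then move it to the exocyclic carbon and at the same time create the trisubstituted C9=C10 alkene with C8 and C11 cis, inside a medium ring where nothing controls that geometry. The internal-carbon regiochemistry of the alkyne coupling is ligand- and ring-size-dependent, and C8 still needs deprotection and oxidation. The chosen route fixes the C9=C10 geometry in the open chain by a Wittig reaction and carries it through a stereoretentive ring closure, and it needs fewer operations after the ring is made.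

Alternative 2: Disconnection of C3–C8 in a cis-fused bicyclo[5.4.0]undecadiene. In the forward step a C8 alkoxide would expel an antiperiplanar C2 mesylate (Grob fragmentation), forming C2=C3 and the C8 ketone and releasing the eleven-membered trienone A2. In its favour: no entropically costly ring closure is needed, since the medium ring is unveiled from a six- and a seven-membered ring, and the C2=C3 geometry follows stereospecifically from the relative configuration; on ring-forming risk this is clearly the stronger plan. Against it: the fragmentation substrate needs contiguous stereocentres at C1, C2, C3, C4, C5 and C8, three of which exist only to be destroyed. The leaving group must lie antiperiplanar to the ring-fusion bond in the cis-fused system. The alkoxide sits next to two alkenes, where retro-aldol and elimination pathways compete. The chosen route instead reaches the quaternary centre in two steps, builds each alkene and stereocentre in the open chain, and is much shorter up to the ring-forming event.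

Alternative 3: Disconnection at C3–C4. In the forward step NiCl2/CrCl2 would turn a cis alkenyl iodide at C3 into an alkenylchromium that adds to a C4 aldehyde, giving the eleven-membered C4 alcohol A3. In its favour: the reaction type is the same reliable one used in the chosen route, and the C5–C9 portion arrives with the C8 oxygen in place, which makes the plan more convergent. Against it: the ring closure must create the C4 stereocentre, which is kept in the target, with no element to control it. Both reacting carbons are hindered: the alkenylchromium is next to the quaternary C1 and the aldehyde next to the fully substituted C5. A correction by oxidation and reduction would have to be done in a ring that already holds a reducible dienone precursor. The chosen route closes at C8, where the aldehyde is unhindered and the new stereocentre is erased, and sets C4 together with C5 earlier under catalyst control.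

Key step: step 2

## Route

Step 1
Reactants: 1 methyl vinyl ketone
Product: 2 2-(triisopropylsilyloxy)buta-1,3-diene
Conditions: TIPSOTf, Et3N, Et2O, 0 °C → rt
Reagents that add atoms: triisopropylsilyl trifluoromethanesulfonate, CC(C)[Si](C(C)C)(C(C)C)OS(=O)(=O)C(F)(F)F
Why: Soft enolisation of the enone by the silyl triflate/amine pair gives the 2-silyloxy diene; the bulky triisopropylsilyl group is chosen because the enol ether must outlast a strong Lewis acid and a basic homologation before it is cut.

Step 2
Reactants: 2 2-(triisopropylsilyloxy)buta-1,3-diene; 3 methacrolein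
Product: 4 (1S)-1-methyl-4-(triisopropylsilyloxy)cyclohex-3-ene-1-carbaldehyde (the formyl carbon is C2)
Conditions: (S)-B-o-tolyl oxazaborolidine from (S)-α,α-diphenylprolinol (20 mol %), Tf2NH (20 mol %), CH2Cl2, −95 → −78 °C; Et3N quench
Reagents that add atoms: none
Why: The triflimide-activated oxazaborolidine binds the formyl oxygen of s-trans methacrolein, a formyl C–H···O contact fixes the complex, and an aryl group of the catalyst covers one face of the C=C bond. Diene 2 adds to the open face in a concerted, asynchronous [4+2] cycloaddition: the diene terminus next to the silyloxy carbon bonds first to the methylene of 3 (C1′–C2′), the C1–C11 bond follows, and one six-membered carbocycle closes suprafacially on both partners. The closest known reaction type is the oxazaborolidinium-catalysed enantioselective Diels–Alder reaction of 2-substituted acroleins with 2-silyloxy dienes. C1 is the only stereocentre formed and is set by the catalyst's choice of enantioface, so endo/exo selectivity is irrelevant. The step needs 1,4-regioselectivity, which the silyloxy donor secures by polarising the diene; this makes the two future arms two and three carbons long up to the cleavage point. It also needs the enol ether to survive the acid, which the bulky silyl group, the low temperature and the amine quench secure. The ring is temporary: its C10=C3′ bond is cut in step 4.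

Step 3
Reactants: 4 (1S)-1-methyl-4-(triisopropylsilyloxy)cyclohex-3-ene-1-carbaldehyde
Product: 6 triisopropyl{[(4S)-4-ethynyl-4-methylcyclohex-1-en-1-yl]oxy}silane, via diazoalkene 5 (not isolated)
Conditions: TMSCHN2, n-BuLi, THF, −78 °C → rt
Reagents that add atoms: (trimethylsilyl)diazomethane, C[Si](C)(C)C=[N+]=[N-]
Why: Colvin rearrangement: the lithiated silyl diazomethane adds to the aldehyde, silanolate is eliminated to give diazoalkene 5, and loss of nitrogen with a 1,2-hydrogen shift gives the alkyne (new carbon C3); the aprotic conditions leave the enol ether intact and the α-quaternary C1 cannot epimerise.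

Step 4
Reactants: 6 triisopropyl{[(4S)-4-ethynyl-4-methylcyclohex-1-en-1-yl]oxy}silane
Product: 8 (4S)-4-ethynyl-6-hydroxy-4-methylhexanoic acid, via methoxy hydroperoxide silyl ester 7 (not isolated)
Conditions: O3, CH2Cl2/MeOH, Sudan red 7B indicator, −78 °C; NaBH4, −78 → 0 °C; aq. HCl to pH 3
Reagents that add atoms: ozone, [O-][O+]=O
Why: Ozone attacks the electron-rich enol ether far faster than the terminal alkyne and cleaves C10=C3′ to a silyl ester at C3′ and a methanol-trapped carbonyl oxide at C10 (7); borohydride reduces the C10 terminus to the alcohol and work-up frees the acid, so the two arms emerge differentiated in one operation.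

Step 5
Reactants: 8 (4S)-4-ethynyl-6-hydroxy-4-methylhexanoic acid
Product: 9 (4S)-4-ethynyl-6-hydroxy-N-methoxy-N,4-dimethylhexanamide
Conditions: MeNHOMe·HCl, EDC·HCl, HOBt, N-methylmorpholine, CH2Cl2, 0 °C → rt
Reagents that add atoms: N,O-dimethylhydroxylamine hydrochloride, CNOC.Cl
Why: Carbodiimide amidation; the amine outcompetes the remote primary alcohol, and the N-methoxy-N-methylamide prepares a clean single addition of a carbon nucleophile.

Step 6
Reactants: 9 (4S)-4-ethynyl-6-hydroxy-N-methoxy-N,4-dimethylhexanamide; 10 isopropenylmagnesium bromide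
Product: 11 (6S)-6-ethynyl-8-hydroxy-2,6-dimethyloct-1-en-3-one
Conditions: 10 (3.5 equiv), THF, −20 → 0 °C; cold aq. NH4Cl
Reagents that add atoms: none
Why: Grignard addition to the N-methoxy-N-methylamide stops at the chelated tetrahedral intermediate and gives the enone on work-up; the extra equivalents are consumed by the O–H and alkyne C–H, which are restored on quenching.

Step 7
Reactants: 11 (6S)-6-ethynyl-8-hydroxy-2,6-dimethyloct-1-en-3-one
Product: 12 (3S)-3-ethynyl-3,7-dimethyl-6-oxooct-7-enal
Conditions: Dess–Martin periodinane, NaHCO3, CH2Cl2, 0 °C → rt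
Reagents that add atoms: none
Why: Mild, buffered oxidation of the primary alcohol to the C10 aldehyde; the enone and alkyne are inert to the hypervalent iodine reagent.

Step 8
Reactants: 13 ethyl (triphenylphosphoranylidene)acetate
Product: 14 ethyl iodo(triphenylphosphoranylidene)acetate
Conditions: I2, K2CO3, MeOH, 0 °C → rt
Reagents that add atoms: iodine, II
Why: Electrophilic iodination of the stabilised ylide followed by deprotonation of the iodophosphonium salt gives the α-iodo ylide, which is stable enough to isolate.

Step 9
Reactants: 12 (3S)-3-ethynyl-3,7-dimethyl-6-oxooct-7-enal; 14 ethyl iodo(triphenylphosphoranylidene)acetate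
Product: 15 ethyl (2Z,5S)-5-ethynyl-2-iodo-5,9-dimethyl-8-oxodeca-2,9-dienoate
Conditions: CH2Cl2, rt → 40 °C
Reagents that add atoms: none
Why: Wittig olefination with a stabilised ylide puts the ester trans to the chain, so iodine ends cis to C11; this (Z)-iodoalkene geometry becomes that of C9=C10, and the ylide reacts with the aldehyde only, not with the ketone.

Step 10
Reactants: 15 ethyl (2Z,5S)-5-ethynyl-2-iodo-5,9-dimethyl-8-oxodeca-2,9-dienoate
Product: 16 ethyl (2Z,5S,8R)-5-ethynyl-8-hydroxy-2-iodo-5,9-dimethyldeca-2,9-dienoate
Conditions: (S)-2-methyl-CBS-oxazaborolidine (20 mol %), catecholborane, toluene, −78 °C; MeOH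
Reagents that add atoms: none
Why: Corey–Bakshi–Shibata reduction: the isopropenyl group acts as the large substituent and the (S)-catalyst delivers hydride to the face that gives the (R)-carbinol at C3′; catecholborane at −78 °C leaves the alkyne, the alkenes and the iodo enoate alone.

Step 11
Reactants: 16 ethyl (2Z,5S,8R)-5-ethynyl-8-hydroxy-2-iodo-5,9-dimethyldeca-2,9-dienoate
Product: 17 (2Z,5S,8R)-5-ethynyl-2-iodo-5,9-dimethyldeca-2,9-diene-1,8-diol
Conditions: i-Bu2AlH (3.5 equiv), CH2Cl2, −78 → −40 °C; Rochelle salt
Reagents that add atoms: none
Why: 1,2-Reduction of the conjugated ester to the allylic alcohol (the future C9 hydroxymethyl group); the C–I bond and the double-bond geometry are untouched at low temperature.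

Step 12
Reactants: 17 (2Z,5S,8R)-5-ethynyl-2-iodo-5,9-dimethyldeca-2,9-diene-1,8-diol
Product: 18 (2Z,5S,8R)-1,8-bis(tert-butyldimethylsilyloxy)-5-ethynyl-2-iodo-5,9-dimethyldeca-2,9-diene
Conditions: TBSCl (2.5 equiv), imidazole, DMF, rt
Reagents that add atoms: tert-butyldimethylsilyl chloride, CC(C)(C)[Si](C)(C)Cl
Why: Both hydroxyls are silylated in one operation; the two ethers last to the final step and are removed together by fluoride.

Step 13
Reactants: 18 (2Z,5S,8R)-1,8-bis(tert-butyldimethylsilyloxy)-5-ethynyl-2-iodo-5,9-dimethyldeca-2,9-diene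
Product: 20 (4S,7R)-7-(tert-butyldimethylsilyloxy)-4-[(2Z)-4-(tert-butyldimethylsilyloxy)-3-iodobut-2-en-1-yl]-4,8-dimethylnon-8-en-2-ynal, via lithium acetylide 19 (not isolated)
Conditions: LiN(i-Pr)2 (1.05 equiv), THF, −78 °C; DMF, −78 → 0 °C; poured into cold aq. KH2PO4
Reagents that add atoms: N,N-dimethylformamide, CN(C)C=O
Why: One equivalent of amide base deprotonates the terminal alkyne without the iodine–lithium exchange an alkyllithium would cause; formylation of 19 and a buffered reverse quench give the ynal and bring in C4.

Step 14
Reactants: 21 α-angelica lactone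
Product: 22 tert-butyldimethyl[(5-methylfuran-2-yl)oxy]silane
Conditions: TBSOTf, Et3N, CH2Cl2, 0 °C
Reagents that add atoms: tert-butyldimethylsilyl trifluoromethanesulfonate, CC(C)(C)[Si](C)(C)OS(=O)(=O)C(F)(F)F
Why: Soft enolisation and O-silylation of the butenolide give the aromatic 2-silyloxyfuran, a γ-nucleophilic dienolate equivalent that carries C5 to C8 and the C5 methyl.

Step 15
Reactants: 20 ynal; 22 tert-butyldimethyl[(5-methylfuran-2-yl)oxy]silane
Product: 24 (5R)-5-[(1R,4S,7R)-7-(tert-butyldimethylsilyloxy)-4-[(2Z)-4-(tert-butyldimethylsilyloxy)-3-iodobut-2-en-1-yl]-1-hydroxy-4,8-dimethylnon-8-en-2-yn-1-yl]-5-methylfuran-2(5H)-one, via trichlorosilyl ether 23 (not isolated)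
Conditions: SiCl4 (1.2 equiv), (S,S)-bis-phosphoramide [two N,N′-dimethyl-1,1′-binaphthyl-2,2′-diamine phosphoramide units joined by a 1,5-pentanediyl bis(N-methylamino) linker] (5 mol %), i-Pr2NEt (10 mol %), CH2Cl2, −78 °C; aq. NaHCO3/KF
Reagents that add atoms: none
Why: Catalytic enantioselective vinylogous Mukaiyama aldol: the phosphoramide-bound trichlorosilyl cation activates the linear ynal, and the furan attacks through its γ-carbon (C5) in an open transition state; the catalyst exposes the Si face of the aldehyde, and the usual threo (like, Si/Si) preference of Lewis-acid additions of 2-silyloxyfurans then gives (4R,5R), with the C6=C7 bond locked cis in the butenolide.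

Step 16
Reactants: 24 propargylic alcohol butenolide
Product: 25 (5R)-5-[(1R,2Z,4S,7R)-7-(tert-butyldimethylsilyloxy)-4-[(2Z)-4-(tert-butyldimethylsilyloxy)-3-iodobut-2-en-1-yl]-1-hydroxy-4,8-dimethylnona-2,8-dien-1-yl]-5-methylfuran-2(5H)-one
Conditions: H2 (1 atm), Pd/CaCO3 poisoned with Pb(OAc)2 (Lindlar catalyst), quinoline, EtOAc, rt, stopped after one equivalent of H2
Reagents that add atoms: none
Why: Lindlar semi-hydrogenation: syn delivery of hydrogen on the poisoned palladium surface gives the cis C2=C3 alkene; the alkyne binds far more strongly than the hindered or conjugated alkenes, and quinoline with a strict hydrogen count limits attack on the C–I bond.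

Step 17
Reactants: 25 cis-alkenyl butenolide
Product: 27 (2Z,4R,5R,6Z,8S,11R)-11-(tert-butyldimethylsilyloxy)-8-[(2Z)-4-(tert-butyldimethylsilyloxy)-3-iodobut-2-en-1-yl]-4,8,12-trimethyltrideca-2,6,12-triene-1,4,5-triol, via lactol 26 (not isolated)
Conditions: i-Bu2AlH (4 equiv), CH2Cl2, −78 → 0 °C; Rochelle salt
Reagents that add atoms: none
Why: Hydride reduction of the butenolide through lactol 26 to the cis-ene-1,4-diol; the ring geometry of the lactone is carried into the C6=C7 alkene and the former ring oxygen becomes the C5 hydroxyl.

Step 18
Reactants: 27 triol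
Product: 28 (2Z,4R,5R,6Z,8S,11R)-11-(tert-butyldimethylsilyloxy)-8-[(2Z)-4-(tert-butyldimethylsilyloxy)-3-iodobut-2-en-1-yl]-4,8,12-trimethyl-1-(triethylsilyloxy)trideca-2,6,12-triene-4,5-diol
Conditions: TESCl (1.05 equiv), imidazole, CH2Cl2, −40 → −20 °C
Reagents that add atoms: chlorotriethylsilane, CC[Si](Cl)(CC)CC
Why: Selective silylation: the primary allylic C8 hydroxyl reacts much faster than the secondary C4 hydroxyl, which is flanked by the fully substituted C5, and than the tertiary C5 hydroxyl.

Step 19
Reactants: 28 C8 triethylsilyl ether diol; 29 3-methylbut-2-enoyl chloride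
Product: 30 (2Z,4R,5R,6Z,8S,11R)-11-(tert-butyldimethylsilyloxy)-8-[(2Z)-4-(tert-butyldimethylsilyloxy)-3-iodobut-2-en-1-yl]-4-hydroxy-4,8,12-trimethyl-1-(triethylsilyloxy)trideca-2,6,12-trien-5-yl 3-methylbut-2-enoate
Conditions: pyridine, DMAP (cat.), CH2Cl2, 0 °C → rt
Reagents that add atoms: none
Why: Nucleophile-catalysed acylation esterifies the secondary C4 hydroxyl and leaves the tertiary one; pyridine as the only stoichiometric base limits deconjugation of the acyl group through a vinylketene, and the ester is introduced only now because all hydride steps are over.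

Step 20
Reactants: 30 C4 ester with free C5 hydroxyl
Product: 31 (2Z,4R,5R,6Z,8S,11R)-11-(tert-butyldimethylsilyloxy)-8-[(2Z)-4-(tert-butyldimethylsilyloxy)-3-iodobut-2-en-1-yl]-4,8,12-trimethyl-1,4-bis(triethylsilyloxy)trideca-2,6,12-trien-5-yl 3-methylbut-2-enoate
Conditions: TESOTf, 2,6-lutidine, CH2Cl2, −78 → −20 °C
Reagents that add atoms: triethylsilyl trifluoromethanesulfonate, CC[Si](CC)(CC)OS(=O)(=O)C(F)(F)F
Why: The silyl triflate caps the hindered tertiary alcohol; this blocks acyl shift from C4 to C5 and prevents lactol formation once C8 becomes an aldehyde.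

Step 21
Reactants: 31 bis(triethylsilyl) ether
Product: 32 (2Z,4R,5R,6Z,8S,11R)-11-(tert-butyldimethylsilyloxy)-8-[(2Z)-4-(tert-butyldimethylsilyloxy)-3-iodobut-2-en-1-yl]-4,8,12-trimethyl-1-oxo-4-(triethylsilyloxy)trideca-2,6,12-trien-5-yl 3-methylbut-2-enoate
Conditions: (COCl)2, DMSO, CH2Cl2, −78 → −30 °C; Et3N, −78 → 0 °C
Reagents that add atoms: none
Why: Under Swern conditions a primary triethylsilyl ether is converted directly into the aldehyde (silyl transfer to chloride, then the usual alkoxysulfonium elimination), while the tertiary triethylsilyl and the tert-butyldimethylsilyl ethers stay; a free cis γ-hydroxy enal is never formed and the low temperature preserves the cis geometry.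

Step 22
Reactants: 32 iodo-enal
Product: 34 eleven-membered allylic alcohol (both C8 epimers; C4 senecioate; C5 triethylsilyl ether; C3′ and C9-hydroxymethyl tert-butyldimethylsilyl ethers; cis C2=C3, C6=C7 and C9=C10), via alkenylchromium dichloride 33 (not isolated)
Conditions: CrCl2 (10 equiv), NiCl2 (2 mol %), DMSO/THF, rt, slow addition, final concentration about 3 mM
Reagents that add atoms: none
Why: Nozaki–Hiyama–Kishi reaction: zerovalent nickel inserts into the C–I bond, transmetalation to trivalent chromium gives 33 with retention of alkene geometry, and 33 adds only to the aldehyde to form C8–C9 and close the eleven-membered ring; the three cis alkenes and the quaternary C1 bend the chain toward closure, high dilution suppresses oligomers, and both C8 epimers are carried on.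

Step 23
Reactants: 34 eleven-membered allylic alcohol
Product: 35 eleven-membered cross-conjugated dienone (C8 ketone; silyl ethers and ester as in 34)
Conditions: Dess–Martin periodinane, NaHCO3, CH2Cl2, 0 °C
Reagents that add atoms: none
Why: Buffered oxidation of the doubly allylic alcohol gives the C8 ketone, merges the two epimers and leaves the cis C6=C7 enone unisomerised.

Step 24
Reactants: 35 eleven-membered dienone
Product: 36 target CNP0311723.4, (1S,4R,5R,3′R)
Conditions: HF·pyridine, pyridine, THF, 0 °C → rt
Reagents that add atoms: none
Why: Buffered fluoride removes the two tert-butyldimethylsilyl ethers and the tertiary triethylsilyl ether under weakly acidic conditions, which avoids the base-induced acyl shift from O4 to O5 and addition chemistry at the hydroxymethyl enone.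

## Compound list

1 | methyl vinyl ketone | CC(=O)C=C | starting material
2 | 2-(triisopropylsilyloxy)buta-1,3-diene | C=CC(=C)O[Si](C(C)C)(C(C)C)C(C)C | intermediate
3 | methacrolein | CC(=C)C=O | starting material
4 | (1S)-1-methyl-4-(triisopropylsilyloxy)cyclohex-3-ene-1-carbaldehyde | O=C[C@]1(C)CC=C(O[Si](C(C)C)(C(C)C)C(C)C)CC1 | intermediate
5 | diazoalkene from 4 (1-diazo-2-substituted ethene, not isolated) | [N-]=[N+]=C=C[C@]1(C)CC=C(O[Si](C(C)C)(C(C)C)C(C)C)CC1 | intermediate
6 | triisopropyl{[(4S)-4-ethynyl-4-methylcyclohex-1-en-1-yl]oxy}silane | C#C[C@]1(C)CC=C(O[Si](C(C)C)(C(C)C)C(C)C)CC1 | intermediate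
7 | triisopropylsilyl (4S)-4-ethynyl-6-hydroperoxy-6-methoxy-4-methylhexanoate (not isolated) | C#C[C@](C)(CC(OC)OO)CCC(=O)O[Si](C(C)C)(C(C)C)C(C)C | intermediate
8 | (4S)-4-ethynyl-6-hydroxy-4-methylhexanoic acid | C#C[C@](C)(CCO)CCC(=O)O | intermediate
9 | (4S)-4-ethynyl-6-hydroxy-N-methoxy-N,4-dimethylhexanamide | C#C[C@](C)(CCO)CCC(=O)N(C)OC | intermediate
10 | isopropenylmagnesium bromide | C=C(C)[Mg]Br | starting material
11 | (6S)-6-ethynyl-8-hydroxy-2,6-dimethyloct-1-en-3-one | C#C[C@](C)(CCO)CCC(=O)C(C)=C | intermediate
12 | (3S)-3-ethynyl-3,7-dimethyl-6-oxooct-7-enal | C#C[C@](C)(CC=O)CCC(=O)C(C)=C | intermediate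
13 | ethyl (triphenylphosphoranylidene)acetate | CCOC(=O)C=P(c1ccccc1)(c1ccccc1)c1ccccc1 | starting material
14 | ethyl iodo(triphenylphosphoranylidene)acetate | CCOC(=O)C(I)=P(c1ccccc1)(c1ccccc1)c1ccccc1 | intermediate
15 | ethyl (2Z,5S)-5-ethynyl-2-iodo-5,9-dimethyl-8-oxodeca-2,9-dienoate | CCOC(=O)/C(I)=C/C[C@@](C)(C#C)CCC(=O)C(C)=C | intermediate
16 | ethyl (2Z,5S,8R)-5-ethynyl-8-hydroxy-2-iodo-5,9-dimethyldeca-2,9-dienoate | CCOC(=O)/C(I)=C/C[C@@](C)(C#C)CC[C@@H](O)C(C)=C | intermediate
17 | (2Z,5S,8R)-5-ethynyl-2-iodo-5,9-dimethyldeca-2,9-diene-1,8-diol | OC/C(I)=C/C[C@@](C)(C#C)CC[C@@H](O)C(C)=C | intermediate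
18 | (2Z,5S,8R)-1,8-bis(tert-butyldimethylsilyloxy)-5-ethynyl-2-iodo-5,9-dimethyldeca-2,9-diene | CC(C)(C)[Si](C)(C)OC/C(I)=C/C[C@@](C)(C#C)CC[C@@H](O[Si](C)(C)C(C)(C)C)C(C)=C | intermediate
19 | lithium acetylide of 18 (not isolated) | CC(C)(C)[Si](C)(C)OC/C(I)=C/C[C@@](C)(C#C[Li])CC[C@@H](O[Si](C)(C)C(C)(C)C)C(C)=C | intermediate
20 | (4S,7R)-7-(tert-butyldimethylsilyloxy)-4-[(2Z)-4-(tert-butyldimethylsilyloxy)-3-iodobut-2-en-1-yl]-4,8-dimethylnon-8-en-2-ynal | CC(C)(C)[Si](C)(C)OC/C(I)=C/C[C@@](C)(C#CC=O)CC[C@@H](O[Si](C)(C)C(C)(C)C)C(C)=C | intermediate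
21 | α-angelica lactone (5-methylfuran-2(3H)-one) | CC1=CCC(=O)O1 | starting material
22 | tert-butyldimethyl[(5-methylfuran-2-yl)oxy]silane | Cc1ccc(O[Si](C)(C)C(C)(C)C)o1 | intermediate
23 | O-trichlorosilyl ether of 24 (not isolated) | CC(C)(C)[Si](C)(C)OC/C(I)=C/C[C@@](C)(C#C[C@@H](O[Si](Cl)(Cl)Cl)[C@]1(C)OC(=O)C=C1)CC[C@@H](O[Si](C)(C)C(C)(C)C)C(C)=C | intermediate
24 | (5R)-5-[(1R,4S,7R)-7-(tert-butyldimethylsilyloxy)-4-[(2Z)-4-(tert-butyldimethylsilyloxy)-3-iodobut-2-en-1-yl]-1-hydroxy-4,8-dimethylnon-8-en-2-yn-1-yl]-5-methylfuran-2(5H)-one | CC(C)(C)[Si](C)(C)OC/C(I)=C/C[C@@](C)(C#C[C@@H](O)[C@]1(C)OC(=O)C=C1)CC[C@@H](O[Si](C)(C)C(C)(C)C)C(C)=C | intermediate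
25 | (5R)-5-[(1R,2Z,4S,7R)-7-(tert-butyldimethylsilyloxy)-4-[(2Z)-4-(tert-butyldimethylsilyloxy)-3-iodobut-2-en-1-yl]-1-hydroxy-4,8-dimethylnona-2,8-dien-1-yl]-5-methylfuran-2(5H)-one | CC(C)(C)[Si](C)(C)OC/C(I)=C/C[C@@](C)(/C=C\[C@@H](O)[C@]1(C)OC(=O)C=C1)CC[C@@H](O[Si](C)(C)C(C)(C)C)C(C)=C | intermediate
26 | lactol from 25 (5-substituted 5-methyl-2,5-dihydrofuran-2-ol, anomeric mixture, not isolated) | CC(C)(C)[Si](C)(C)OC/C(I)=C/C[C@@](C)(/C=C\[C@@H](O)[C@]1(C)OC(O)C=C1)CC[C@@H](O[Si](C)(C)C(C)(C)C)C(C)=C | intermediate
27 | (2Z,4R,5R,6Z,8S,11R)-11-(tert-butyldimethylsilyloxy)-8-[(2Z)-4-(tert-butyldimethylsilyloxy)-3-iodobut-2-en-1-yl]-4,8,12-trimethyltrideca-2,6,12-triene-1,4,5-triol | CC(C)(C)[Si](C)(C)OC/C(I)=C/C[C@@](C)(/C=C\[C@@H](O)[C@](C)(O)/C=C\CO)CC[C@@H](O[Si](C)(C)C(C)(C)C)C(C)=C | intermediate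
28 | 1-O-triethylsilyl ether of 27 | CC(C)(C)[Si](C)(C)OC/C(I)=C/C[C@@](C)(/C=C\[C@@H](O)[C@](C)(O)/C=C\CO[Si](CC)(CC)CC)CC[C@@H](O[Si](C)(C)C(C)(C)C)C(C)=C | intermediate
29 | 3-methylbut-2-enoyl chloride | CC(C)=CC(=O)Cl | starting material
30 | 5-O-(3-methylbut-2-enoyl) ester of 28 (target C4 ester, free C5 hydroxyl) | CC(C)(C)[Si](C)(C)OC/C(I)=C/C[C@@](C)(/C=C\[C@@H](OC(=O)C=C(C)C)[C@](C)(O)/C=C\CO[Si](CC)(CC)CC)CC[C@@H](O[Si](C)(C)C(C)(C)C)C(C)=C | intermediate
31 | 4-O-triethylsilyl ether of 30 | CC(C)(C)[Si](C)(C)OC/C(I)=C/C[C@@](C)(/C=C\[C@@H](OC(=O)C=C(C)C)[C@](C)(O[Si](CC)(CC)CC)/C=C\CO[Si](CC)(CC)CC)CC[C@@H](O[Si](C)(C)C(C)(C)C)C(C)=C | intermediate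
32 | (2Z,4R,5R,6Z,8S,11R)-11-(tert-butyldimethylsilyloxy)-8-[(2Z)-4-(tert-butyldimethylsilyloxy)-3-iodobut-2-en-1-yl]-4,8,12-trimethyl-1-oxo-4-(triethylsilyloxy)trideca-2,6,12-trien-5-yl 3-methylbut-2-enoate | CC(C)(C)[Si](C)(C)OC/C(I)=C/C[C@@](C)(/C=C\[C@@H](OC(=O)C=C(C)C)[C@](C)(O[Si](CC)(CC)CC)/C=C\C=O)CC[C@@H](O[Si](C)(C)C(C)(C)C)C(C)=C | intermediate
33 | alkenylchromium dichloride from 32 (not isolated) | CC(C)(C)[Si](C)(C)OC/C([Cr](Cl)Cl)=C/C[C@@](C)(/C=C\[C@@H](OC(=O)C=C(C)C)[C@](C)(O[Si](CC)(CC)CC)/C=C\C=O)CC[C@@H](O[Si](C)(C)C(C)(C)C)C(C)=C | intermediate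
34 | eleven-membered C8 alcohol (both C8 epimers), protected as in 32 | C=C(C)[C@H](O[Si](C)(C)C(C)(C)C)CC[C@]1(C)/C=C\[C@@H](OC(=O)C=C(C)C)[C@](C)(O[Si](CC)(CC)CC)/C=C\C(O)/C(CO[Si](C)(C)C(C)(C)C)=C\C1 | intermediate
35 | eleven-membered C8 ketone, protected | C=C(C)[C@H](O[Si](C)(C)C(C)(C)C)CC[C@]1(C)/C=C\[C@@H](OC(=O)C=C(C)C)[C@](C)(O[Si](CC)(CC)CC)/C=C\C(=O)/C(CO[Si](C)(C)C(C)(C)C)=C\C1 | intermediate
36 | CNP0311723.4 | C=C(C)[C@H](O)CC[C@]1(C)/C=C\[C@@H](OC(=O)C=C(C)C)[C@](C)(O)/C=C\C(=O)/C(CO)=C\C1 | target

## Step count and least certain steps

Total step count: 24 (steps 8 and 14 prepare side-branch reagents). Longest linear sequence: 22 steps from methyl vinyl ketone 1 (steps 1–7, 9–13 and 15–24).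

**Step 2 (key step).** The most likely failure is erosion of the enantiofacial selection, or protodesilylation and stepwise Mukaiyama–Michael oligomerisation of diene 2 under the strongly acidic catalyst. The enol ether is the only memory of which arm is which, so any loss of it is fatal. Fallback, from methacrolein 3 back to alkyne 6: a hydrogen-bond-catalysed cycloaddition of 3 with 1-(dimethylamino)-3-(tert-butyldimethylsilyloxy)buta-1,3-diene is run in the presence of the enantiomer of α,α,α′,α′-tetra(1-naphthyl)-2,2-dimethyl-1,3-dioxolane-4,5-dimethanol that leads to the (S)-quaternary centre. It gives (1S)-4-(tert-butyldimethylsilyloxy)-2-(dimethylamino)-1-methylcyclohex-3-ene-1-carbaldehyde F1. Colvin homologation as in step 3 gives the 1-ethynyl analogue F2. HF in acetonitrile hydrolyses the enol ether and eliminates the amine to give (4S)-4-ethynyl-4-methylcyclohex-2-en-1-one F3. Conjugate reduction with K[s-Bu3BH] and trapping of the enolate with TIPSOTf then gives 6; the enol ether double bond is placed by the position of the enone, so the two arms stay distinct.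

**Step 15 (vinylogous aldol).** The likely failure is insufficient simple diastereoselection at C4, or incomplete facial control at the quaternary C5, because the existing stereocentres are too remote to help and the γ-methyl group changes the steric picture of the open transition state. Epimers at C5 are diastereomers of 24 and would have to be separated. Fallback for C4, from 24 (as the C4 mixture) back to 24: Dess–Martin oxidation gives ynone F4, (5R)-5-methyl-5-(2-alkynoyl)furan-2(5H)-one with the rest of 24 unchanged. Asymmetric transfer hydrogenation with RuCl(p-cymene)[(S,S)-TsDPEN] in HCO2H/Et3N re-forms the carbinol under reagent control, the alkyne acting as the directing π-substituent, to give the (4R)-alcohol.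

**Step 16 (semi-hydrogenation).** The likely failure is hydrogenolysis of the alkenyl C–I bond on palladium, or slow uptake at the hindered alkyne that lets the isopropenyl or butenolide alkene be reduced. Fallback, from 24 directly to 25: reduction with zinc activated by Cu(OAc)2 and AgNO3 in MeOH/H2O. This is electron transfer from the metal surface to the alkyne, which the propargylic hydroxyl activates, followed by cis protonation. No palladium hydride is involved and zinc does not insert into unactivated alkenyl iodides under these conditions. No new compound is made.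

**Step 22 (ring closure).** The likely failure is intermolecular coupling or protodemetalation of alkenylchromium 33 before it reaches the aldehyde, because of the strain of the eleven-membered ring and the entropic cost of closing it; cis-to-trans isomerisation of the enal during a slow reaction is a second risk. Fallback, from 31 back to 34, closing the ring by olefin metathesis instead of carbonyl addition: the NiCl2/CrCl2 coupling is run intermolecularly on 31 with excess acrolein, which is reliable, to give bis-allylic alcohol F5 (31 with CH(OH)CH=CH2 in place of iodine). Ring-closing metathesis with the second-generation Grubbs catalyst, RuCl2(=CHPh)(PCy3)(H2IMes), at high dilution then joins the new vinyl group to C6. The old C7–C8 end leaves as allyl triethylsilyl ether and the cis C6=C7 bond is formed inside the ring, giving 34. The catalyst loads on the unhindered vinyl group, and the isopropenyl, senecioate and C2=C3 alkenes are much less reactive.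

## Further compounds

F1 | step 2 | (1S)-4-(tert-butyldimethylsilyloxy)-2-(dimethylamino)-1-methylcyclohex-3-ene-1-carbaldehyde | O=C[C@]1(C)C(N(C)C)C=C(O[Si](C)(C)C(C)(C)C)CC1
F2 | step 2 | 1-ethynyl analogue of F1 (3-(dimethylamino)-4-ethynyl-4-methylcyclohex-1-enyl tert-butyldimethylsilyl ether, quaternary centre as in F1) | C#C[C@]1(C)C(N(C)C)C=C(O[Si](C)(C)C(C)(C)C)CC1
F3 | step 2 | (4S)-4-ethynyl-4-methylcyclohex-2-en-1-one | C#C[C@]1(C)C=CC(=O)CC1
F4 | step 15 | ynone from 24 (C4 ketone, (5R)-butenolide) | CC(C)(C)[Si](C)(C)OC/C(I)=C/C[C@@](C)(C#CC(=O)[C@]1(C)OC(=O)C=C1)CC[C@@H](O[Si](C)(C)C(C)(C)C)C(C)=C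
F0 | step 16 | none | none
F5 | step 22 | acrolein adduct of 31 (1-hydroxyprop-2-enyl group on C9 in place of iodine, C8 epimers) | CC(C)(C)[Si](C)(C)OC/C(C(O)C=C)=C/C[C@@](C)(/C=C\[C@@H](OC(=O)C=C(C)C)[C@](C)(O[Si](CC)(CC)CC)/C=C\CO[Si](CC)(CC)CC)CC[C@@H](O[Si](C)(C)C(C)(C)C)C(C)=C
A1 | alternative 1 | eleven-membered ring with exocyclic methylene on C9, C10 triethylsilyl ether, C8 p-methoxybenzyl ether, C4 senecioate, C5 triethylsilyl ether, C3′ tert-butyldimethylsilyl ether | C=C(C)[C@H](O[Si](C)(C)C(C)(C)C)CC[C@]1(C)/C=C\[C@@H](OC(=O)C=C(C)C)[C@](C)(O[Si](CC)(CC)CC)/C=C\[C@H](OCc2ccc(OC)cc2)C(=C)[C@@H](O[Si](CC)(CC)CC)C1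
A2 | alternative 2 | eleven-membered trienone with C4 and C5 triethylsilyl ethers and tert-butyldimethylsilyl ethers on O3′ and on the C9 hydroxymethyl group | C=C(C)[C@H](O[Si](C)(C)C(C)(C)C)CC[C@]1(C)/C=C\[C@@H](O[Si](CC)(CC)CC)[C@](C)(O[Si](CC)(CC)CC)/C=C\C(=O)/C(CO[Si](C)(C)C(C)(C)C)=C\C1
A3 | alternative 3 | eleven-membered C4 alcohol with C5 and C8 triethylsilyl ethers and tert-butyldimethylsilyl ethers on O3′ and on the C9 hydroxymethyl group | C=C(C)[C@H](O[Si](C)(C)C(C)(C)C)CC[C@]1(C)/C=C\[C@@H](O)[C@](C)(O[Si](CC)(CC)CC)/C=C\[C@H](O[Si](CC)(CC)CC)/C(CO[Si](C)(C)C(C)(C)C)=C\C1
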